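The rate constants belong to no real substance; the result is computed.

You cannot bank the target in this flask: the step that forms it also runs back, and it relaxes in a time short against the run, so the target stays tied to the starting material beside it.

    starting material ⇌ dormant form (K1 = 6.1, k1 = 0.00776 s⁻¹)
    starting material + protic impurity → quenched substrate (k2 = 0.217 L mol⁻¹ s⁻¹)
    starting material ⇌ isomer of the product (K3 = 2.70, k3 = 0.00511 s⁻¹)
    starting material ⇌ target (K4 = 1.57, k4 = 0.00985 s⁻¹)
    starting material ⇌ third isomer (K5 = 1.73, k5 = 0.00698 s⁻¹)
    2 starting material → self-condensation product (k6 = 0.00402 L mol⁻¹ s⁻¹)

starting material 0.10 M; protic impurity 0.0200 M; time 6.0 h

- in percentages every species weighs as the starting material in it: one self-condensation product counts as two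
- a doubled species enters its step squared and goes two at a time
- what has gone from starting material into another species counts as reacted, even if it can come back
- run time (flask): 6.0 h

- conversion of starting material at 6.0 h
- amount of target at 6.0 h, in percent of the starting material charged
- amount of isomer of the product at 6.0 h, in percent of the starting material charged
- amount of third isomer at 6.0 h, in percent of the starting material charged
- amount of target if the flask were left three thousand times as long, in percent of the starting material charged

Count turnovers, fastest first. Target and starting material relax with a half-life of 0.716 min, and the run holds about 502 of those. Step 3 is the slowest reversible step, yet its forward half-life of 2.26 min is short against the run. So I treat the five linked forms as one pool. Starting material weighs one, each other form weighs its constant, and the dormant form, the resting state, weighs most. The weights add up to 13.1. The rule I carry is the target's share of the pool, its constant over that sum: 12.0%.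

Next comes the protic impurity, the limiting reagent of step 2. If it takes its whole charge, the pool is 0.0800 M, with free [starting material] near 0.00611 M. At that level the impurity's half-life is 8.72 min, short against the run, so I let it finish.

Last comes self-condensation, which goes with [starting material] squared. It gives the pool a first half-life of 74.1 h, longer than the run and longer than the impurity's half-life. The run is 0.0810 of that half-life, so the pool ends near 0.0740 M. My target is then 8.87%.

The forecast gives conversion 94.5%, target 8.7%, isomer of the product 14.9%, third isomer 9.6% and long-run target 0.039%. Its ground: “Slow second-order self-condensation then drains that pool”. Its target is lower than mine.

This flask gives conversion 94.4%, target 8.72%, isomer of the product 15.0%, third isomer 9.61% and long-run target 0.0393%, so the forecast holds. With the way back from target struck out, the target reads 82.0%. Divide 8.72% by the share and the pool still holds 72.7% of the charge after 6.00 h. Take off the 5.55% of starting material, and 67.1% of the charge counts as converted yet stands in forms that can come back.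

In the neighbour flask with 0.080 M of protic impurity, the subtraction leaves 0.0200 M, and the share gives 2.40% of target. That flask gives 2.22%, with quenched substrate at 80.0%.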